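**Strategy.** Ring A (C1, C10, C11, C12, C13, C14; briarane numbering) is built by an intramolecular Diels–Alder reaction that forms C10–C1 and C13–C14 at once. The dienophile is (S)-4-hydroxy-3-methylcyclopent-2-enone, whose carbons become C14, C1, C2, C3 and C4; the diene is a butanolide-bearing dienol that carries C5 to C13. A diisopropylsilylene bridge between the oxygens on C2 and C9, both retained in the target, fixes the regiochemistry and relays the C2 and C9 stereocentres to the quaternary C1, to C10 and to C14. Baeyer–Villiger cleavage of the cyclopentanone then installs the C14 oxygen and frees C4 for a Nozaki–Hiyama–Kishi closure of the ten-membered ring.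

Key step: step 15

Numbering: C1 is the ring-fusion carbon bearing the C15 methyl; C2 carries the isobutyrate; C3 is CH2; C4, C9 and C14 carry the acetates; C5(=C6) carries the C16 methyl; C7 is the lactone O–CH; C8 is the tertiary carbinol; C10 is the ring-fusion CH; C11 carries the exocyclic C20 methylene; C17 (C18 methyl) and C19 (C=O) complete the lactone.

Assumption: L-erythrulose, prop-2-yn-1-ol and (4S)-4-[(tert-butyldimethylsilyl)oxy]cyclopent-2-en-1-one are taken as commercial. CIP descriptors of intermediates can differ from those of the target where substituent priorities change; the SMILES are decisive.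

## Route

Step 1
Reactants: 1 L-erythrulose
Product: 2 3,4-O-isopropylidene-L-erythrulose
Conditions: 2,2-dimethoxypropane, acetone, camphorsulfonic acid (cat.), 0 °C to rt
Reagents that add atoms: 2,2-dimethoxypropane, CC(C)(OC)OC
Why: Acid-catalysed transacetalization closes the five-membered dioxolane on the vicinal C7/C6 diol and leaves the C9 hydroxyl free; the C7 stereocentre of the chiral pool is untouched (acetonide protection).

Step 2
Reactants: 2 3,4-O-isopropylidene-L-erythrulose
Product: 3 1-O-TBDPS-3,4-O-isopropylidene-L-erythrulose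
Conditions: t-BuPh2SiCl, imidazole, DMF, 0 °C
Reagents that add atoms: tert-butyl(chloro)diphenylsilane, CC(C)(C)[Si](Cl)(c1ccccc1)c1ccccc1
Why: Silylation of the only hydroxyl gives a bulky, non-chelating ether on C9, which matters for the facial control of step 3.

Step 3
Reactants: 3 1-O-TBDPS-3,4-O-isopropylidene-L-erythrulose
Product: 4 aldol adduct (methyl ester, tertiary C8 alcohol, both C17 epimers)
Conditions: methyl propanoate, LiN(iPr)2, THF, −78 °C; then 3 precomplexed with MgBr2·OEt2 in CH2Cl2, −78 °C; aq. NH4Cl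
Reagents that add atoms: methyl propanoate, CCC(=O)OC
Why: Aldol addition of the ester enolate to the ketone under Cram-chelate control, in which magnesium bridges the ketone oxygen and the dioxolane oxygen on C7 and the enolate enters anti to C6, should set C8 as required; C17 forms unselectively and is corrected in step 4.

Step 4
Reactants: 4 aldol adduct
Product: 6 lactone diol (17R), via lactone diol C17-epimer mixture 5 (not isolated)
Conditions: p-TsOH·H2O (cat.), MeOH/H2O, 40 °C; concentrate; then DBU (cat.), toluene, 60 °C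
Reagents that add atoms: none
Why: Acetonide hydrolysis frees the C7 hydroxyl, which closes the five-membered lactone on the methyl ester, and base-mediated enolization then equilibrates C17 to the epimer with the methyl trans to the bulky silyloxymethyl group on C8 (cis to the hydroxyl), which is the required configuration (thermodynamic control).

Step 5
Reactants: 6 lactone diol (17R)
Product: 7 C6 aldehyde
Conditions: Dess–Martin periodinane, NaHCO3, CH2Cl2, 0 °C to rt
Reagents that add atoms: none
Why: Buffered Dess–Martin oxidation converts the primary alcohol to the aldehyde while the tertiary C8 hydroxyl is inert and the neutral conditions spare the α-oxygenated C7 centre.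

Step 6
Reactants: 7 C6 aldehyde
Product: 8 (Z)-vinyl iodide
Conditions: EtPPh3I, n-BuLi, THF, 0 °C; I2, −78 °C; NaN(SiMe3)2, −20 °C; then 7, −78 °C
Reagents that add atoms: ethyltriphenylphosphonium iodide, CC[P+](c1ccccc1)(c1ccccc1)c1ccccc1.[I-]; iodine, II
Why: The Stork–Zhao–Wittig olefination with the α-iodo ylide is kinetically cis-selective and places iodine cis to C7, which fixes the Z geometry of C5=C6; the ylide does not deprotonate the tertiary alcohol and the cold, fast addition should spare C7.

Step 7
Reactants: 8 (Z)-vinyl iodide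
Product: 9 C8,C9 diol
Conditions: Bu4NF, AcOH, THF, 0 °C to rt
Reagents that add atoms: none
Why: Buffered fluoride cleaves the silyl ether without opening the lactone or epimerizing C17 (desilylation).

Step 8
Reactants: 9 C8,C9 diol
Product: 11 C9 aldehyde with C8 triethylsilyl ether, via hydroxy aldehyde 10 (not isolated)
Conditions: IBX, DMSO, rt; extractive work-up; then Et3SiOTf, 2,6-lutidine, CH2Cl2, −78 °C
Reagents that add atoms: triethylsilyl trifluoromethanesulfonate, CC[Si](CC)(CC)OS(=O)(=O)C(F)(F)F
Why: IBX oxidizes the primary alcohol of the 1,2-diol without glycol cleavage and the silyl triflate caps the tertiary hydroxyl so that it cannot chelate in step 11; the aldehyde has a quaternary α-carbon and cannot epimerize.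

Step 9
Reactants: 12 prop-2-yn-1-ol
Product: 14 (2Z)-2-(iodomethylidene)but-3-en-1-ol, via cyclic alkenylmagnesium alkoxide 13 (not isolated)
Conditions: vinylmagnesium chloride (3.5 equiv), THF/cyclohexane, reflux; then I2, THF, −78 to 0 °C
Reagents that add atoms: vinylmagnesium chloride, C=C[Mg]Cl; iodine, II
Why: Hydroxyl-directed anti-carbomagnesiation (Fallis) puts the vinyl group on the proximal alkyne carbon and magnesium on the distal one in a five-membered chelate, and iodinolysis with retention gives the iodide cis to CH2OH and trans to vinyl.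

Step 10
Reactants: 14 (2Z)-2-(iodomethylidene)but-3-en-1-ol
Product: 15 TBS ether of 14
Conditions: t-BuMe2SiCl, imidazole, CH2Cl2, 0 °C
Reagents that add atoms: tert-butyl(chloro)dimethylsilane, CC(C)(C)[Si](C)(C)Cl
Why: Standard silylation of the primary allylic alcohol (future C20 oxygen).

Step 11
Reactants: 11 C9 aldehyde with C8 triethylsilyl ether; 15 TBS ether of 14
Product: 18 dienol (9S), via dienyllithium 16 (not isolated), via dienylzinc bromide 17 (not isolated)
Conditions: 15, t-BuLi (2 equiv), Et2O, −78 °C; ZnBr2, −78 to 0 °C; (−)-MIB (cat.), N,N,N′,N′-tetraethylethylenediamine, toluene; then 11, −20 °C; aq. NH4Cl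
Reagents that add atoms: none
Why: Iodine–lithium exchange and transmetalation retain the alkene geometry, and the amino alcohol–zinc catalyst should deliver the dienyl group to the Si face of the α-quaternary aldehyde (ligand-controlled asymmetric alkenylzinc addition) to give the 9S carbinol, the organozinc leaving lactone and vinyl iodide untouched.

Step 12
Reactants: 19 (4S)-4-[(tert-butyldimethylsilyl)oxy]cyclopent-2-en-1-one
Product: 21 (4S)-4-[(tert-butyldimethylsilyl)oxy]-3-methylcyclopent-2-en-1-one, via trans silyl enol ether 20 (not isolated)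
Conditions: MeLi, CuI, Et2O, 0 °C; then 19, Me3SiCl, THF, −78 °C; then Pd(OAc)2 (1 equiv), MeCN, rt
Reagents that add atoms: lithium dimethylcuprate (from methyllithium and CuI), C[Cu-]C.[Li+]
Why: Cuprate conjugate addition anti to the silyloxy group with enolate trapping, then Saegusa–Ito oxidation, restores the enone with the methyl on the β-carbon (future C1); the transient methine centre is destroyed and the C2 stereocentre is untouched.

Step 13
Reactants: 21 (4S)-4-[(tert-butyldimethylsilyl)oxy]-3-methylcyclopent-2-en-1-one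
Product: 22 (4S)-4-hydroxy-3-methylcyclopent-2-en-1-one
Conditions: HF (48% aq.), MeCN, 0 °C
Reagents that add atoms: none
Why: Acidic desilylation avoids the base-induced elimination to which γ-hydroxy enones are prone.

Step 14
Reactants: 18 dienol (9S); 22 (4S)-4-hydroxy-3-methylcyclopent-2-en-1-one
Product: 24 silaketal, via chlorosilane 23 (not isolated)
Conditions: 18, iPr2SiCl2 (excess), imidazole, CH2Cl2, 0 °C to rt; evaporate excess silane; then 22, imidazole, DMAP (cat.), DMF, rt
Reagents that add atoms: dichlorodi(propan-2-yl)silane, CC(C)[Si](Cl)(Cl)C(C)C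
Why: Stepwise displacement of the two chlorides, hindered C9 alcohol first and unhindered C2 alcohol second, gives the unsymmetrical silaketal without homodimers; the tertiary C8 oxygen is already silylated.

Step 15
Reactants: 24 silaketal
Product: 25 tetracyclic cycloadduct
Conditions: toluene (0.005 M), BHT (cat.), 170 °C, sealed tube
Reagents that add atoms: none
Why: A thermal, concerted but asynchronous [4+2] cycloaddition joins the diene terminus C10 to the enone β-carbon C1 and C13 to the α-carbon C14; the closest known reaction type is the silaketal-tethered (temporary silicon connection) intramolecular Diels–Alder reaction of a dienol with a hydroxylated dienophile. Ring A closes as the six-membered cycloadduct ring, and the seven-membered 1,3-dioxa-2-silepane (C1, C2, O, Si, O, C9, C10) closes in the fused mode imposed by the five-atom tether, which dictates the regiochemistry and matches the polarity of the partners (the more nucleophilic, substituted diene terminus meets the enone β-carbon). C1 and C14 are set by the C2 stereocentre, because the short O–Si–O link lets the diene reach only the enone face syn to the C2 oxygen, and the cis ring fusion follows from the cyclic dienophile. C10 is set by C9: allylic 1,3-strain with the silyloxymethyl group on C11 holds the C9 hydrogen in the diene plane, so the tethering oxygen delivers the dienophile to one diene face while the bulky lactone on C8 points away. The required exo orientation of the cyclopentenone (C9 trans to C2 on ring A) is the only one that satisfies both tether ends, since the endo mode would drive the C2–O bond into the diene at C11. The selectivity needed is therefore complete facial control on both partners, secured by the tether and the two pre-set stereocentres; the weak point is the low reactivity of a β,β-disubstituted enone, which intramolecularity and temperature must overcome.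

Step 16
Reactants: 25 tetracyclic cycloadduct
Product: 26 δ-lactone (C14–O–C4)
Conditions: Me3SiOOSiMe3, SnCl4 (cat.), trans-N,N′-bis(p-tolylsulfonyl)cyclohexane-1,2-diamine (cat.), 4 Å molecular sieves, CH2Cl2, −20 °C to rt
Reagents that add atoms: bis(trimethylsilyl) peroxide, C[Si](C)(C)OO[Si](C)(C)C
Why: In this Baeyer–Villiger oxidation the more substituted ring-fusion carbon C14 migrates with retention (C3 is deactivated by the β-oxygen), which places the oxygen on C14 with the target configuration, and the silyl peroxide system is chosen because it oxidizes ketones without epoxidizing the C11=C12 olefin.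

Step 17
Reactants: 26 δ-lactone (C14–O–C4)
Product: 27 C14 alcohol with C4 Weinreb amide
Conditions: MeNH(OMe)·HCl, AlMe3, CH2Cl2, 0 °C; then 26, 0 °C; aq. potassium sodium tartrate
Reagents that add atoms: N,O-dimethylhydroxylamine hydrochloride, CNOC.Cl
Why: Weinreb aminolysis with the aluminium amide should open the unhindered six-membered lactone in preference to the α-methyl, β-quaternary butanolide, releasing the C14 hydroxyl and leaving C4 one reduction away from the aldehyde.

Step 18
Reactants: 27 C14 alcohol with C4 Weinreb amide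
Product: 28 C14 acetate
Conditions: Ac2O, pyridine, DMAP (cat.), CH2Cl2, 0 °C
Reagents that add atoms: acetic anhydride, CC(=O)OC(C)=O
Why: Acetylation of the only free hydroxyl installs the first target acetate and blocks relactonization.

Step 19
Reactants: 28 C14 acetate
Product: 29 tetraol (C2, C8, C9, C20 hydroxyls)
Conditions: HF·pyridine, pyridine, THF, 0 °C to rt
Reagents that add atoms: none
Why: Buffered fluoride removes the silylene bridge and the TBS and triethylsilyl ethers in one operation while acetate, amide, lactone and vinyl iodide survive.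

Step 20
Reactants: 29 tetraol
Product: 32 triol with C11=C20 exocyclic methylene, via allylic sulfonylhydrazine 30 (not isolated), via allylic diazene 31 (not isolated)
Conditions: PPh3, DEAD, 2-nitrobenzenesulfonohydrazide, N-methylmorpholine, −30 °C; then rt
Reagents that add atoms: none
Why: In this Myers reductive 1,3-transposition, Mitsunobu displacement of the only unhindered (primary allylic) hydroxyl, loss of sulfinic acid and sigmatropic loss of N2 from the diazene deliver hydrogen to C12 and move the double bond to C11=C20; no stereocentre is formed.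

Step 21
Reactants: 32 triol with C11=C20 exocyclic methylene
Product: 33 C9,C14-diacetate
Conditions: Me2SnCl2 (5 mol %), AcCl (1.1 equiv), iPr2NEt, THF, 0 °C
Reagents that add atoms: acetyl chloride, CC(Cl)=O
Why: In the tin-catalysed monoacylation of 1,2-diols only the C8/C9 diol forms the stannylene chelate, which activates the secondary O9 and leaves the isolated C2 hydroxyl and the tertiary C8 hydroxyl free.

Step 22
Reactants: 33 C9,C14-diacetate
Product: 34 C2 isobutyrate
Conditions: (i-PrCO)2O, Et3N, DMAP (cat.), CH2Cl2, rt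
Reagents that add atoms: 2-methylpropanoic anhydride, CC(C)C(=O)OC(=O)C(C)C
Why: DMAP-catalysed acylation esterifies the last secondary hydroxyl (C2) while the tertiary C8 hydroxyl is inert.

Step 23
Reactants: 34 C2 isobutyrate
Product: 35 seco aldehyde (C4 aldehyde, C5 vinyl iodide)
Conditions: Cp2Zr(H)Cl (2.5 equiv), THF, rt; aqueous work-up
Reagents that add atoms: none
Why: The Schwartz reagent reduces the Weinreb amide to the aldehyde through a stable zirconated hemiaminal and is known to tolerate esters, so the three esters and the lactone should survive.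

Step 24
Reactants: 35 seco aldehyde
Product: 36 macrocyclic allylic alcohol (4R)
Conditions: CrCl2, Kishi-type chiral oxazoline sulfonamide ligand, Et3N, THF; NiCl2 (cat.); 35 added slowly (0.002 M), rt
Reagents that add atoms: none
Why: In this Nozaki–Hiyama–Kishi macrocyclization, nickel-catalysed activation of the C5–I bond with retention of the Z geometry, transmetalation to chromium and addition to the C4 aldehyde close the ten-membered ring, and the ligand enantiomer is chosen to direct attack to the Si face of the aldehyde, which gives 4R.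

Step 25
Reactants: 36 macrocyclic allylic alcohol (4R)
Product: 37 target CNP0189561.1
Conditions: Ac2O, pyridine, DMAP (cat.), CH2Cl2, rt
Reagents that add atoms: acetic anhydride, CC(=O)OC(C)=O
Why: Acetylation of the secondary allylic C4 hydroxyl completes the ester pattern; the hindered tertiary C8 hydroxyl stays free.

## Compound list

1 | L-erythrulose, (3S)-1,3,4-trihydroxybutan-2-one | OC[C@H](O)C(=O)CO | starting material
2 | (S)-1-(2,2-dimethyl-1,3-dioxolan-4-yl)-2-hydroxyethan-1-one | CC1(C)OC[C@H](O1)C(=O)CO | intermediate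
3 | (S)-2-[(tert-butyldiphenylsilyl)oxy]-1-(2,2-dimethyl-1,3-dioxolan-4-yl)ethan-1-one | CC1(C)OC[C@H](O1)C(=O)CO[Si](c2ccccc2)(c2ccccc2)C(C)(C)C | intermediate
4 | methyl (3R)-4-[(tert-butyldiphenylsilyl)oxy]-3-[(4S)-2,2-dimethyl-1,3-dioxolan-4-yl]-3-hydroxy-2-methylbutanoate, both C2 epimers | COC(=O)C(C)[C@@](O)(CO[Si](c2ccccc2)(c2ccccc2)C(C)(C)C)[C@@H]1COC(C)(C)O1 | intermediate
5 | (4R,5S)-4-{[(tert-butyldiphenylsilyl)oxy]methyl}-4-hydroxy-5-(hydroxymethyl)-3-methyloxolan-2-one, C3 epimer mixture | OC[C@@H]1OC(=O)C(C)[C@@]1(O)CO[Si](c2ccccc2)(c2ccccc2)C(C)(C)C | intermediate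
6 | (3R,4R,5S)-4-{[(tert-butyldiphenylsilyl)oxy]methyl}-4-hydroxy-5-(hydroxymethyl)-3-methyloxolan-2-one | OC[C@@H]1OC(=O)[C@H](C)[C@@]1(O)CO[Si](c2ccccc2)(c2ccccc2)C(C)(C)C | intermediate
7 | (2R,3R,4R)-3-{[(tert-butyldiphenylsilyl)oxy]methyl}-3-hydroxy-4-methyl-5-oxooxolane-2-carbaldehyde | O=C[C@@H]1OC(=O)[C@H](C)[C@@]1(O)CO[Si](c2ccccc2)(c2ccccc2)C(C)(C)C | intermediate
8 | (3R,4R,5S)-4-{[(tert-butyldiphenylsilyl)oxy]methyl}-4-hydroxy-5-[(Z)-2-iodoprop-1-en-1-yl]-3-methyloxolan-2-one | I/C(C)=C\[C@@H]1OC(=O)[C@H](C)[C@@]1(O)CO[Si](c2ccccc2)(c2ccccc2)C(C)(C)C | intermediate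
9 | (3R,4R,5S)-4-hydroxy-4-(hydroxymethyl)-5-[(Z)-2-iodoprop-1-en-1-yl]-3-methyloxolan-2-one | I/C(C)=C\[C@@H]1OC(=O)[C@H](C)[C@@]1(O)CO | intermediate
10 | (2S,3S,4R)-3-hydroxy-2-[(Z)-2-iodoprop-1-en-1-yl]-4-methyl-5-oxooxolane-3-carbaldehyde | I/C(C)=C\[C@@H]1OC(=O)[C@H](C)[C@@]1(O)C=O | intermediate
11 | (2S,3S,4R)-2-[(Z)-2-iodoprop-1-en-1-yl]-4-methyl-5-oxo-3-[(triethylsilyl)oxy]oxolane-3-carbaldehyde | I/C(C)=C\[C@@H]1OC(=O)[C@H](C)[C@@]1(O[Si](CC)(CC)CC)C=O | intermediate
12 | prop-2-yn-1-ol | C#CCO | starting material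
13 | 4-ethenyl-2,5-dihydro-1,2-oxamagnesole (cyclic alkenylmagnesium alkoxide) | C=CC1=C[Mg]OC1 | intermediate
14 | (2Z)-2-(iodomethylidene)but-3-en-1-ol | I/C=C(\CO)C=C | intermediate
15 | tert-butyl{[(2Z)-2-(iodomethylidene)but-3-en-1-yl]oxy}dimethylsilane | I/C=C(\CO[Si](C)(C)C(C)(C)C)C=C | intermediate
16 | dienyllithium from 15 (lithium in place of iodine, geometry retained) | [Li]/C=C(\CO[Si](C)(C)C(C)(C)C)C=C | intermediate
17 | dienylzinc bromide from 16 | Br[Zn]/C=C(\CO[Si](C)(C)C(C)(C)C)C=C | intermediate
18 | (3R,4R,5S)-4-[(1S,2Z)-3-{[(tert-butyldimethylsilyl)oxy]methyl}-1-hydroxypenta-2,4-dien-1-yl]-5-[(Z)-2-iodoprop-1-en-1-yl]-3-methyl-4-[(triethylsilyl)oxy]oxolan-2-one (C9 cis to the silyloxymethyl group across C10=C11) | I/C(C)=C\[C@@H]1OC(=O)[C@H](C)[C@@]1(O[Si](CC)(CC)CC)[C@@H](O)/C=C(\CO[Si](C)(C)C(C)(C)C)C=C | intermediate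
19 | (4S)-4-[(tert-butyldimethylsilyl)oxy]cyclopent-2-en-1-one | O=C1C=C[C@@H](O[Si](C)(C)C(C)(C)C)C1 | starting material
20 | tert-butyldimethyl({(1S,2S)-2-methyl-4-[(trimethylsilyl)oxy]cyclopent-3-en-1-yl}oxy)silane (trans) | C[C@H]1C=C(O[Si](C)(C)C)C[C@@H]1O[Si](C)(C)C(C)(C)C | intermediate
21 | (4S)-4-[(tert-butyldimethylsilyl)oxy]-3-methylcyclopent-2-en-1-one | CC1=CC(=O)C[C@@H]1O[Si](C)(C)C(C)(C)C | intermediate
22 | (4S)-4-hydroxy-3-methylcyclopent-2-en-1-one | CC1=CC(=O)C[C@@H]1O | intermediate
23 | O9-[chloro(diisopropyl)silyl] ether of dienol 18 | I/C(C)=C\[C@@H]1OC(=O)[C@H](C)[C@@]1(O[Si](CC)(CC)CC)[C@@H](O[Si](Cl)(C(C)C)C(C)C)/C=C(\CO[Si](C)(C)C(C)(C)C)C=C | intermediate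
24 | silaketal: O9 of dienol 18 and O2 of enone 22 joined through Si(i-Pr)2 | I/C(C)=C\[C@@H]1OC(=O)[C@H](C)[C@@]1(O[Si](CC)(CC)CC)[C@@H](O[Si](C(C)C)(C(C)C)O[C@H]2CC(=O)C=C2C)/C=C(\CO[Si](C)(C)C(C)(C)C)C=C | intermediate
25 | tetracyclic cycloadduct: ring A cyclohexene (C11=C12) cis-fused at C1–C14 to the C4 cyclopentanone and trans-fused at C1–C10 to the dioxasilepane; C15 methyl and H14 on one face, C2 and C4 on the other, C9 trans to C2 | CC(C)(C)[Si](C)(C)OCC1=CC[C@H](C5=O)[C@]2(C)[C@@H](O[Si](C(C)C)(C(C)C)O[C@H]([C@]3(O[Si](CC)(CC)CC)[C@@H](C)C(=O)O[C@H]3/C=C(/C)I)[C@@H]12)C5 | intermediate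
26 | δ-lactone from 25 (oxygen inserted between C14 and C4, configuration at C14 retained) | CC(C)(C)[Si](C)(C)OCC1=CC[C@H](OC5=O)[C@]2(C)[C@@H](O[Si](C(C)C)(C(C)C)O[C@H]([C@]3(O[Si](CC)(CC)CC)[C@@H](C)C(=O)O[C@H]3/C=C(/C)I)[C@@H]12)C5 | intermediate
27 | ring-opened C14 alcohol with C4 N-methoxy-N-methylamide | CC(C)(C)[Si](C)(C)OCC1=CC[C@H](O)[C@]2(C)[C@@H](O[Si](C(C)C)(C(C)C)O[C@H]([C@]3(O[Si](CC)(CC)CC)[C@@H](C)C(=O)O[C@H]3/C=C(/C)I)[C@@H]12)CC(=O)N(C)OC | intermediate
28 | C14 acetate of 27 | CC(C)(C)[Si](C)(C)OCC1=CC[C@H](OC(C)=O)[C@]2(C)[C@@H](O[Si](C(C)C)(C(C)C)O[C@H]([C@]3(O[Si](CC)(CC)CC)[C@@H](C)C(=O)O[C@H]3/C=C(/C)I)[C@@H]12)CC(=O)N(C)OC | intermediate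
29 | tetraol: 28 with free C2, C8, C9 and C20 hydroxyls | I/C(C)=C\[C@@H]1OC(=O)[C@H](C)[C@@]1(O)[C@@H](O)[C@H]1C(CO)=CC[C@H](OC(C)=O)[C@]1(C)[C@@H](O)CC(=O)N(C)OC | intermediate
30 | N-(C20-allyl)-N-(2-nitrobenzenesulfonyl)hydrazine from 29 | I/C(C)=C\[C@@H]1OC(=O)[C@H](C)[C@@]1(O)[C@@H](O)[C@H]1C(CN(N)S(=O)(=O)c2ccccc2[N+](=O)[O-])=CC[C@H](OC(C)=O)[C@]1(C)[C@@H](O)CC(=O)N(C)OC | intermediate
31 | C20 allylic diazene | I/C(C)=C\[C@@H]1OC(=O)[C@H](C)[C@@]1(O)[C@@H](O)[C@H]1C(CN=N)=CC[C@H](OC(C)=O)[C@]1(C)[C@@H](O)CC(=O)N(C)OC | intermediate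
32 | triol with exocyclic C11=C20 methylene and C12 methylene | I/C(C)=C\[C@@H]1OC(=O)[C@H](C)[C@@]1(O)[C@@H](O)[C@H]1C(=C)CC[C@H](OC(C)=O)[C@]1(C)[C@@H](O)CC(=O)N(C)OC | intermediate
33 | C9,C14-diacetate (C2 and C8 hydroxyls free) | I/C(C)=C\[C@@H]1OC(=O)[C@H](C)[C@@]1(O)[C@@H](OC(C)=O)[C@H]1C(=C)CC[C@H](OC(C)=O)[C@]1(C)[C@@H](O)CC(=O)N(C)OC | intermediate
34 | C2 isobutyrate of 33 | I/C(C)=C\[C@@H]1OC(=O)[C@H](C)[C@@]1(O)[C@@H](OC(C)=O)[C@H]1C(=C)CC[C@H](OC(C)=O)[C@]1(C)[C@@H](OC(=O)C(C)C)CC(=O)N(C)OC | intermediate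
35 | seco aldehyde (C4 aldehyde, C5 Z-vinyl iodide) | I/C(C)=C\[C@@H]1OC(=O)[C@H](C)[C@@]1(O)[C@@H](OC(C)=O)[C@H]1C(=C)CC[C@H](OC(C)=O)[C@]1(C)[C@@H](OC(=O)C(C)C)CC=O | intermediate
36 | 4-O-deacetyl target (4R allylic alcohol, ten-membered ring closed) | C=C1CC[C@H](OC(C)=O)[C@]2(C)[C@@H](OC(=O)C(C)C)C[C@@H](O)/C(C)=C\[C@@H]3OC(=O)[C@H](C)[C@@]3(O)[C@@H](OC(C)=O)[C@@H]12 | intermediate
37 | CNP0189561.1, (1R,2S,4R,5Z,7S,8S,9S,10S,14S,17R) in briarane numbering | C=C1CC[C@H](OC(C)=O)[C@]2(C)[C@@H](OC(=O)C(C)C)C[C@@H](OC(C)=O)/C(C)=C\[C@@H]3OC(=O)[C@H](C)[C@@]3(O)[C@@H](OC(C)=O)[C@@H]12 | target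

## Summary

Total step count: 25. Longest linear sequence: 21 steps (steps 1–8, 11, 14–25).

Steps most likely to fail:

1. Step 15. The β,β-disubstituted enone may be too poor a dienophile, so that thermal decomposition of the dienyl silaketal outruns the cycloaddition. The fallback activates the dienophile as its 2-bromo derivative and sets out from 21. Bromination and dehydrobromination (Br2, then Et3N, CH2Cl2, 0 °C) should give the bromo enone F1, and aqueous HF the bromo hydroxy enone F2. Union with chlorosilane 23 as in step 14 gives the bromo silaketal F3. Because 2-halo enones are much more reactive dienophiles, the same tether-controlled cycloaddition should then run near 80 °C to the α-bromo ketone F4. Zinc dust in acetic acid cleaves the C14–Br bond through the zinc enolate, which is protonated on the convex face to restore the cis ring fusion, and the route is rejoined at 25.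

2. Step 16. Epoxidation of the C11=C12 olefin or Lewis-acid loss of silyl groups may compete with the Baeyer–Villiger oxidation. The fallback sets out from 25 and accepts both oxidations: excess mCPBA with NaHCO3 in CH2Cl2 should give the epoxy lactone F5. Deoxygenation of the epoxide with Cp2TiCl (from Cp2TiCl2 and Zn, THF), by β-titanoxy radical formation and elimination, regenerates the olefin and returns to 26.

3. Step 24. Facial selectivity at the C4 aldehyde may be poor if the macrocyclic bias overrides the ligand. The fallback sets out from 35: ligand-free cyclization (CrCl2, NiCl2 cat., DMSO, high dilution) gives the carbinol as a C4 epimer mixture F6. Dess–Martin oxidation converges both epimers to the macrocyclic enone F7. Reduction with the (S)-methyl-CBS oxazaborolidine and BH3·SMe2, in which the C5 alkenyl group acts as the large substituent, should give the 4R alcohol and return to 36.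

Further compounds
F1 | step 15 | (4S)-2-bromo-4-[(tert-butyldimethylsilyl)oxy]-3-methylcyclopent-2-en-1-one | CC1=C(Br)C(=O)C[C@@H]1O[Si](C)(C)C(C)(C)C
F2 | step 15 | (4S)-2-bromo-4-hydroxy-3-methylcyclopent-2-en-1-one | CC1=C(Br)C(=O)C[C@@H]1O
F3 | step 15 | bromo silaketal (24 with bromine on the enone α-carbon) | I/C(C)=C\[C@@H]1OC(=O)[C@H](C)[C@@]1(O[Si](CC)(CC)CC)[C@@H](O[Si](C(C)C)(C(C)C)O[C@H]2CC(=O)C(Br)=C2C)/C=C(\CO[Si](C)(C)C(C)(C)C)C=C
F4 | step 15 | C14-bromo cycloadduct (25 with bromine in place of H14) | CC(C)(C)[Si](C)(C)OCC1=CC[C@](Br)(C5=O)[C@]2(C)[C@@H](O[Si](C(C)C)(C(C)C)O[C@H]([C@]3(O[Si](CC)(CC)CC)[C@@H](C)C(=O)O[C@H]3/C=C(/C)I)[C@@H]12)C5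
F5 | step 16 | 11,12-epoxide of lactone 26 (epoxide configuration not defined) | CC(C)(C)[Si](C)(C)OCC16OC6C[C@H](OC5=O)[C@]2(C)[C@@H](O[Si](C(C)C)(C(C)C)O[C@H]([C@]3(O[Si](CC)(CC)CC)[C@@H](C)C(=O)O[C@H]3/C=C(/C)I)[C@@H]12)C5
F6 | step 24 | macrocyclic allylic alcohol as C4 epimer mixture | C=C1CC[C@H](OC(C)=O)[C@]2(C)[C@@H](OC(=O)C(C)C)CC(O)/C(C)=C\[C@@H]3OC(=O)[C@H](C)[C@@]3(O)[C@@H](OC(C)=O)[C@@H]12
F7 | step 24 | macrocyclic C4 enone | C=C1CC[C@H](OC(C)=O)[C@]2(C)[C@@H](OC(=O)C(C)C)CC(=O)/C(C)=C\[C@@H]3OC(=O)[C@H](C)[C@@]3(O)[C@@H](OC(C)=O)[C@@H]12
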